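Time buys nothing in the red run: from its first reading at 0.200 h onward, Z, E and Q show no trend beyond the scatter.

| flask | Z | G | remark | time |
|---|---|---|---|---|
| red | 1.1 M | 2 equiv | run made earlier |  |
| green | 0.80 M | 3 equiv | run made earlier |  |
| flask | 0.80 M | 2.00 equiv |  | 2.5 h |

| run | time / h | Z / % | E / % | Q / % |
|---|---|---|---|---|
| red | 0.200 | 7.7 | 29.4 | 59.9 |
| red | 0.333 | 7.0 | 30.1 | 59.7 |
| red | 0.500 | 9.5 | 28.5 | 60.7 |
| red | 0.833 | 9.5 | 29.4 | 61.8 |
| red | 1.50 | 8.2 | 29.4 | 59.0 |
| red | 2.50 | 7.8 | 27.6 | 57.8 |
| green | 0.200 | 1.2 | 12.6 | 78.6 |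
| green | 0.667 | 1.2 | 5.7 | 81.6 |
| green | 1.33 | 1.1 | 7.6 | 80.3 |
| green | 2.00 | 1.1 | 9.4 | 80.2 |
| green | 2.50 | 1.3 | 7.5 | 80.0 |

(each reading ± 1 percentage point)

- which holds at 2.5 h: what has brought the reaction to rest, or that it has not come to rest (it is still moving / G has run out first / forward and back rates have come level / all of Z has reacted)
- part of the Z gone at 2.5 h
- the E standing at 2.5 h, as a percentage of the Z charged
- the Q standing at 2.5 h, as a percentage of the Z charged

- reactions considered so far: Z + G -> E + J; G + E -> Q + J; G + Q -> L + J; 2 G -> D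
- the reaction counts as stopped when no species that holds the Z changes by six tenths of a point or more over the second half of the time

Z, E and Q each take up one G and release one J, while 2 G give D. Every step is bimolecular as written, so scaling the concentrations at fixed equivalents keeps the rate ratios and stretches the clock. From red to this flask the stretch is 1.38, so this flask should be still by 0.275 h, far earlier than the 2.5 h asked.

The bench rule counts one substitution per G charged. Red's mean readings test it: Z 8.28 %, E 29.1 %, Q 59.8 %, with L as the gap in the balance, 2.83 %. The G yield, substitutions on Z per G charged, is then 0.786, below the rule's 1. Green's means give 0.664, lower than red's, so the yield read in one of these two runs does not carry unchanged to the other. This flask has red's equivalents, so it takes red's yield: G as limiting reagent, 1.26 M of J, 91.7 % of Z gone, E 29.1 % and Q 59.8 %.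

The forecast says G has run out first, with 91.7 % of Z gone, E 29 % and Q 59.7 %, on the ground that “Dilution only slows the clock.”

In the flask, G has run out first, with 91.5 % of Z gone, E 28.9 % and Q 59.3 %.

    Z + G → E + J (k = 0.0160 M⁻¹ s⁻¹)
    G + E → Q + J (k = 0.0120 M⁻¹ s⁻¹)
    G + Q → L + J (k = 7.60 × 10⁻⁴ M⁻¹ s⁻¹)
    2 G → D (k = 0.00180 M⁻¹ s⁻¹)

At 2.50 h this flask holds 1.26 M of J, a G yield of 0.787, with G at 0 % of its charge. The neighbour charged with 3.40 equiv stands closer in equivalents to green than to red, and green's yield gives it 1.81 M of J. The neighbour holds 1.72 M at 2.50 h, so its yield is 0.631, lower than green's. In that neighbour, G stands at 0 % of its charge, Q at 79.8 % and L at 17.4 %.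

The numbers in the tables stem from a simulated flask from invented constants; the scatter is artificial.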